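**Plan**

- Retrosynthesis: the two benzyl ethers and the C3–O bond are removed first. The pyranone is then opened at O1–C2 to an aryl 1,3-dicarbonyl unit, which is stored as a 3,5-diarylisoxazole. The isoxazole is cut at C3–C4 and at its O–C2 bond into a ring A nitrile oxide and a ring B arylacetylene.
- Enabling feature: the future C4 hangs on C4a, whose two neighbours C5 and C8a both carry oxygen. The nitrile oxide carbon therefore sits between two ortho alkoxy groups, so the dipole resists dimerisation and can be isolated and used stoichiometrically.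
- Forward: the ring A dipole is made in five steps from 1,2,3,4-tetramethoxybenzene and the ring B alkyne in three steps from methyl 3,5-dihydroxy-4-methoxybenzoate. The isoxazole ring forms first; N–O cleavage and acid then close the pyranone (ring C). C3 hydroxylation, O-methylation and hydrogenolysis finish the route.
- Stereochemistry: the target has no stereocentre and none is created on the main route.

Key step: step 9

Remark: 1,2,3,4-tetramethoxybenzene, methyl 3,5-dihydroxy-4-methoxybenzoate and the Bestmann–Ohira reagent are taken as catalogue chemicals; the aldoxime is drawn as its E isomer and the hydroximoyl chloride and enaminoketone as their Z isomers, geometries that have no bearing on the outcome.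

**Route**

Step 1
Reactants: 1 1,2,3,4-tetramethoxybenzene
Product: 4 2,3,4,5-tetramethoxyphenol, via aryllithium 2 (not isolated), via dimethyl arylboronate 3 (not isolated)
Conditions: n-BuLi, TMEDA, THF, 0 °C; B(OMe)3, −78 °C to rt; then 30% H2O2, AcOH, 0 °C
Reagents that add atoms: hydrogen peroxide, OO
Why: Directed ortho-lithiation beside a methoxy group (the two free positions are equivalent), trapping with trimethyl borate and oxidative 1,2-migration from boron to oxygen is the standard lithiation–borylation–oxidation route from an anisole to a phenol.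

Step 2
Reactants: 4 2,3,4,5-tetramethoxyphenol
Product: 5 1,2,3,4-tetramethoxy-5-(methoxymethoxy)benzene
Conditions: MOMCl, i-Pr2NEt, CH2Cl2, 0 °C to rt
Reagents that add atoms: chloromethyl methyl ether, COCCl
Why: O-Alkylation of the phenol with MOMCl under amine base (acetal protection) gives an ether that survives organolithium, oxidant and hot neutral conditions, directs the next metalation and is removed by acid at the ring-closure stage.

Step 3
Reactants: 5 1,2,3,4-tetramethoxy-5-(methoxymethoxy)benzene
Product: 7 2-(methoxymethoxy)-3,4,5,6-tetramethoxybenzaldehyde, via aryllithium 6 (not isolated)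
Conditions: n-BuLi, TMEDA, THF, −20 to 0 °C; DMF, −78 °C to rt; then H2O
Reagents that add atoms: N,N-dimethylformamide, CN(C)C=O
Why: The only ring hydrogen lies between the OMOM and OMe groups, so directed ortho-metalation can occur nowhere else, and the aryllithium is formylated with DMF (Bouveault-type formylation).

Step 4
Reactants: 7 2-(methoxymethoxy)-3,4,5,6-tetramethoxybenzaldehyde
Product: 8 (E)-2-(methoxymethoxy)-3,4,5,6-tetramethoxybenzaldehyde oxime
Conditions: NH2OH·HCl, NaOAc, EtOH/H2O, rt
Reagents that add atoms: hydroxylamine hydrochloride, Cl.NO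
Why: Condensation of an aromatic aldehyde with hydroxylamine under acetate buffer gives the aldoxime (oxime formation), and the buffered medium spares the MOM acetal.

Step 5
Reactants: 8 (E)-2-(methoxymethoxy)-3,4,5,6-tetramethoxybenzaldehyde oxime
Product: 10 2-(methoxymethoxy)-3,4,5,6-tetramethoxybenzonitrile oxide, via hydroximoyl chloride 9 (not isolated)
Conditions: NCS, DMF, 0 °C to rt; then Et3N, 0 °C
Reagents that add atoms: none
Why: C-Chlorination of the aldoxime with NCS and 1,3-dehydrochlorination with Et3N is the standard nitrile oxide preparation; the ring has no free position to chlorinate, and the two ortho alkoxy groups shield the dipole from furoxan formation, so it should be isolable like other 2,6-disubstituted benzonitrile oxides.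

Step 6
Reactants: 11 methyl 3,5-dihydroxy-4-methoxybenzoate
Product: 12 methyl 3,5-bis(benzyloxy)-4-methoxybenzoate
Conditions: BnBr, K2CO3, DMF, 60 °C
Reagents that add atoms: benzyl bromide, BrCc1ccccc1
Why: Williamson etherification of both phenols with benzyl bromide and carbonate, to which the ester and the methyl ether are inert.

Step 7
Reactants: 12 methyl 3,5-bis(benzyloxy)-4-methoxybenzoate
Product: 13 [3,5-bis(benzyloxy)-4-methoxyphenyl]methanol
Conditions: LiAlH4, THF, 0 °C to rt
Reagents that add atoms: none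
Why: Hydride reduction of the aryl ester to the benzylic alcohol with LiAlH4, which leaves benzyl and methyl ethers untouched.

Step 8
Reactants: 13 [3,5-bis(benzyloxy)-4-methoxyphenyl]methanol
Product: 15 1,3-bis(benzyloxy)-5-ethynyl-2-methoxybenzene, via aldehyde 14 (not isolated)
Conditions: activated MnO2, THF, rt; then dimethyl (1-diazo-2-oxopropyl)phosphonate, K2CO3, MeOH, rt
Reagents that add atoms: dimethyl (1-diazo-2-oxopropyl)phosphonate (Bestmann–Ohira reagent), COP(=O)(OC)C(=[N+]=[N-])C(C)=O
Why: MnO2 oxidises benzylic alcohols to aldehydes without over-oxidation, and the aldehyde is homologated in the same flask by the Ohira–Bestmann variant of the Seyferth–Gilbert reaction (Horner–Wadsworth–Emmons addition, loss of N2, 1,2-hydrogen shift of the alkylidene carbene), a known tandem sequence for activated alcohols.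

Step 9
Reactants: 10 2-(methoxymethoxy)-3,4,5,6-tetramethoxybenzonitrile oxide; 15 1,3-bis(benzyloxy)-5-ethynyl-2-methoxybenzene
Product: 16 5-[3,5-bis(benzyloxy)-4-methoxyphenyl]-3-[2-(methoxymethoxy)-3,4,5,6-tetramethoxyphenyl]isoxazole
Conditions: PhMe, 80 °C (slight excess of 15)
Reagents that add atoms: none
Why: Concerted, asynchronous [3+2] Huisgen cycloaddition of the nitrile oxide to the alkyne, in which the dipole carbon bonds to the terminal alkyne carbon (the future C3–C4 bond) and the dipole oxygen to the aryl-bearing carbon (the temporary O–C2 bond). The closest known reactions are the additions of isolable 2,6-disubstituted benzonitrile oxides such as mesitonitrile oxide and 2,6-dimethoxybenzonitrile oxide to arylacetylenes, which give 3,5-diarylisoxazoles. The isoxazole ring closes by intermolecular suprafacial cycloaddition with both σ bonds made in one step, and no stereocentre arises because the product is aromatic. The step needs regioselectivity for the 3,5- over the 3,4-isomer and chemoselectivity for cycloaddition over dimerisation or isomerisation of the dipole. The first is secured by the unsubstituted alkyne terminus, which carries the larger HOMO coefficient and is the only site that can accept a dipole carbon flanked by two ortho alkoxy groups, the second by those same ortho groups, which block furoxan formation, and by a temperature below that of nitrile oxide to isocyanate rearrangement.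

Step 10
Reactants: 16 5-[3,5-bis(benzyloxy)-4-methoxyphenyl]-3-[2-(methoxymethoxy)-3,4,5,6-tetramethoxyphenyl]isoxazole
Product: 17 (Z)-3-amino-1-[3,5-bis(benzyloxy)-4-methoxyphenyl]-3-[2-(methoxymethoxy)-3,4,5,6-tetramethoxyphenyl]prop-2-en-1-one
Conditions: Mo(CO)6, MeCN/H2O, 80 °C
Reagents that add atoms: none
Why: Zerovalent molybdenum inserts into the weak N–O bond and, with water as proton source, releases the β-enaminoketone (reductive isoxazole ring opening), under conditions that leave benzyl and MOM ethers intact, unlike catalytic hydrogenation.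

Step 11
Reactants: 17 (Z)-3-amino-1-[3,5-bis(benzyloxy)-4-methoxyphenyl]-3-[2-(methoxymethoxy)-3,4,5,6-tetramethoxyphenyl]prop-2-en-1-one
Product: 19 2-[3,5-bis(benzyloxy)-4-methoxyphenyl]-5,6,7,8-tetramethoxy-4H-chromen-4-one, via 1,3-diketone 18 (not isolated)
Conditions: 3 M aq HCl, THF, 60 °C
Reagents that add atoms: water, O
Why: Dilute acid cleaves the MOM acetal and hydrolyses the vinylogous amide to the 2-hydroxyaryl 1,3-diketone, which closes ring C by the cyclodehydration known from Baker–Venkataraman flavone syntheses (6-exo-trig attack of the phenol oxygen on the ring B ketone, then loss of water), while benzyl and methyl aryl ethers survive.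

Step 12
Reactants: 19 2-[3,5-bis(benzyloxy)-4-methoxyphenyl]-5,6,7,8-tetramethoxy-4H-chromen-4-one
Product: 22 2-[3,5-bis(benzyloxy)-4-methoxyphenyl]-3-hydroxy-5,6,7,8-tetramethoxy-4H-chromen-4-one, via 3-lithioflavone 20 (not isolated), via dimethyl flavon-3-ylboronate 21 (not isolated)
Conditions: LiN(iPr)2, THF, −78 °C; B(OMe)3, −78 to 0 °C; then 30% H2O2, AcOH, 0 °C to rt
Reagents that add atoms: hydrogen peroxide, OO
Why: Flavones are deprotonated at C3 by lithium amides at low temperature, and trapping the vinyllithium with trimethyl borate followed by peroxide oxidation (lithiation–borylation–oxidation) is a documented route to 3-hydroxyflavones; C3–H is the most acidic site and the benzylic ether hydrogens are not removed by LiN(iPr)2 at −78 °C.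

Step 13
Reactants: 22 2-[3,5-bis(benzyloxy)-4-methoxyphenyl]-3-hydroxy-5,6,7,8-tetramethoxy-4H-chromen-4-one
Product: 23 2-[3,5-bis(benzyloxy)-4-methoxyphenyl]-3,5,6,7,8-pentamethoxy-4H-chromen-4-one
Conditions: MeI, K2CO3, acetone, reflux
Reagents that add atoms: iodomethane, CI
Why: Williamson O-methylation of the enolic 3-hydroxyl, the only free OH in the molecule, with MeI and carbonate.

Step 14
Reactants: 23 2-[3,5-bis(benzyloxy)-4-methoxyphenyl]-3,5,6,7,8-pentamethoxy-4H-chromen-4-one
Product: 24 2-(3,5-dihydroxy-4-methoxyphenyl)-3,5,6,7,8-pentamethoxy-4H-chromen-4-one (3',5'-dihydroxy-3,5,6,7,8,4'-hexamethoxyflavone)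
Conditions: H2 (1 atm), Pd/C, EtOAc/MeOH, rt
Reagents that add atoms: none
Why: Hydrogenolysis of the two aryl benzyl ethers over zerovalent palladium on carbon at ambient pressure, conditions under which the tetrasubstituted C2–C3 double bond of a 3-methoxyflavone should not be reduced.

**Compound list**

1 | 1,2,3,4-tetramethoxybenzene | COc1ccc(OC)c(OC)c1OC | starting material
2 | (2,3,4,5-tetramethoxyphenyl)lithium | [Li]c1cc(OC)c(OC)c(OC)c1OC | intermediate
3 | dimethyl (2,3,4,5-tetramethoxyphenyl)boronate | COB(OC)c1cc(OC)c(OC)c(OC)c1OC | intermediate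
4 | 2,3,4,5-tetramethoxyphenol | COc1cc(O)c(OC)c(OC)c1OC | intermediate
5 | 1,2,3,4-tetramethoxy-5-(methoxymethoxy)benzene | COCOc1cc(OC)c(OC)c(OC)c1OC | intermediate
6 | [2,3,4,5-tetramethoxy-6-(methoxymethoxy)phenyl]lithium | [Li]c1c(OCOC)c(OC)c(OC)c(OC)c1OC | intermediate
7 | 2-(methoxymethoxy)-3,4,5,6-tetramethoxybenzaldehyde | COCOc1c(OC)c(OC)c(OC)c(OC)c1C=O | intermediate
8 | (E)-2-(methoxymethoxy)-3,4,5,6-tetramethoxybenzaldehyde oxime | COCOc1c(OC)c(OC)c(OC)c(OC)c1/C=N/O | intermediate
9 | (Z)-N-hydroxy-2-(methoxymethoxy)-3,4,5,6-tetramethoxybenzimidoyl chloride | COCOc1c(OC)c(OC)c(OC)c(OC)c1/C(Cl)=N/O | intermediate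
10 | 2-(methoxymethoxy)-3,4,5,6-tetramethoxybenzonitrile oxide | COCOc1c(OC)c(OC)c(OC)c(OC)c1C#[N+][O-] | intermediate
11 | methyl 3,5-dihydroxy-4-methoxybenzoate | COC(=O)c1cc(O)c(OC)c(O)c1 | starting material
12 | methyl 3,5-bis(benzyloxy)-4-methoxybenzoate | COC(=O)c1cc(OCc2ccccc2)c(OC)c(OCc2ccccc2)c1 | intermediate
13 | [3,5-bis(benzyloxy)-4-methoxyphenyl]methanol | OCc1cc(OCc2ccccc2)c(OC)c(OCc2ccccc2)c1 | intermediate
14 | 3,5-bis(benzyloxy)-4-methoxybenzaldehyde | O=Cc1cc(OCc2ccccc2)c(OC)c(OCc2ccccc2)c1 | intermediate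
15 | 1,3-bis(benzyloxy)-5-ethynyl-2-methoxybenzene | C#Cc1cc(OCc2ccccc2)c(OC)c(OCc2ccccc2)c1 | intermediate
16 | 5-[3,5-bis(benzyloxy)-4-methoxyphenyl]-3-[2-(methoxymethoxy)-3,4,5,6-tetramethoxyphenyl]isoxazole | COCOc1c(OC)c(OC)c(OC)c(OC)c1-c1cc(-c2cc(OCc3ccccc3)c(OC)c(OCc3ccccc3)c2)on1 | intermediate
17 | (Z)-3-amino-1-[3,5-bis(benzyloxy)-4-methoxyphenyl]-3-[2-(methoxymethoxy)-3,4,5,6-tetramethoxyphenyl]prop-2-en-1-one | COCOc1c(OC)c(OC)c(OC)c(OC)c1/C(N)=C/C(=O)c1cc(OCc2ccccc2)c(OC)c(OCc2ccccc2)c1 | intermediate
18 | 1-[3,5-bis(benzyloxy)-4-methoxyphenyl]-3-(2-hydroxy-3,4,5,6-tetramethoxyphenyl)propane-1,3-dione | COc1c(O)c(C(=O)CC(=O)c2cc(OCc3ccccc3)c(OC)c(OCc3ccccc3)c2)c(OC)c(OC)c1OC | intermediate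
19 | 2-[3,5-bis(benzyloxy)-4-methoxyphenyl]-5,6,7,8-tetramethoxy-4H-chromen-4-one | COc1c(OC)c(OC)c2c(=O)cc(-c3cc(OCc4ccccc4)c(OC)c(OCc4ccccc4)c3)oc2c1OC | intermediate
20 | {2-[3,5-bis(benzyloxy)-4-methoxyphenyl]-5,6,7,8-tetramethoxy-4-oxo-4H-chromen-3-yl}lithium | COc1c(OC)c(OC)c2c(=O)c([Li])c(-c3cc(OCc4ccccc4)c(OC)c(OCc4ccccc4)c3)oc2c1OC | intermediate
21 | dimethyl {2-[3,5-bis(benzyloxy)-4-methoxyphenyl]-5,6,7,8-tetramethoxy-4-oxo-4H-chromen-3-yl}boronate | COB(OC)c1c(-c2cc(OCc3ccccc3)c(OC)c(OCc3ccccc3)c2)oc2c(OC)c(OC)c(OC)c(OC)c2c1=O | intermediate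
22 | 2-[3,5-bis(benzyloxy)-4-methoxyphenyl]-3-hydroxy-5,6,7,8-tetramethoxy-4H-chromen-4-one | COc1c(OC)c(OC)c2c(=O)c(O)c(-c3cc(OCc4ccccc4)c(OC)c(OCc4ccccc4)c3)oc2c1OC | intermediate
23 | 2-[3,5-bis(benzyloxy)-4-methoxyphenyl]-3,5,6,7,8-pentamethoxy-4H-chromen-4-one | COc1c(OC)c(OC)c2c(=O)c(OC)c(-c3cc(OCc4ccccc4)c(OC)c(OCc4ccccc4)c3)oc2c1OC | intermediate
24 | 2-(3,5-dihydroxy-4-methoxyphenyl)-3,5,6,7,8-pentamethoxy-4H-chromen-4-one | COc1c(O)cc(-c2oc3c(OC)c(OC)c(OC)c(OC)c3c(=O)c2OC)cc1O | target

**Step count and risks**

Total step count: 14. Longest linear sequence: 11 steps (steps 1–5, then 9–14); the ring B branch (steps 6–8) joins at step 9.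

Steps most likely to fail:

1. Step 12. Deprotonation at C3 may be slow or may compete with addition of the amide base at C2 and opening of the pyranone, and the boronate next to the carbonyl may protodeboronate before it is oxidised. Fallback: starting from flavone 19, the C2–C3 double bond is epoxidised with dimethyldioxirane (acetone/CH2Cl2, 0 °C) to rac-2-[3,5-bis(benzyloxy)-4-methoxyphenyl]-2,3-epoxy-5,6,7,8-tetramethoxy-2,3-dihydro-4H-chromen-4-one F1. Catalytic p-TsOH in CH2Cl2 then opens the epoxide at C2 and the resulting cation loses the C3 proton to give flavonol 22, where the route continues with step 13.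

2. Step 9. Cycloaddition of the hindered, electron-rich dipole to an electron-rich arylacetylene may be slow enough that thermal isomerisation of the nitrile oxide to the isocyanate, or its decomposition, overtakes it. Fallback: starting from benzylic alcohol 13, the MnO2 oxidation is stopped at aldehyde 14, which is isolated and methylenated (Ph3PCH3Br, KOtBu, THF; Wittig reaction) to 1,3-bis(benzyloxy)-2-methoxy-5-vinylbenzene F2. Nitrile oxide 10 should add to this styrene, a more reactive dipolarophile than the alkyne, at room temperature with the same orientation to give racemic 5-[3,5-bis(benzyloxy)-4-methoxyphenyl]-3-[2-(methoxymethoxy)-3,4,5,6-tetramethoxyphenyl]-4,5-dihydroisoxazole F3. Dehydrogenation with activated MnO2 in hot toluene aromatises it to isoxazole 16, which rejoins the route at step 10.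

3. Step 11. Hydrolysis of the vinylogous amide may lag behind MOM cleavage and call for acid strong enough to cleave a benzyl ether or the peri 5-methoxy group, or hydrolysis at C4 may stay incomplete. Fallback: starting from isoxazole 16, the MOM group is removed first (HCl, MeOH, rt), which the isoxazole and the benzyl ethers tolerate, to give 2-{5-[3,5-bis(benzyloxy)-4-methoxyphenyl]isoxazol-3-yl}-3,4,5,6-tetramethoxyphenol F4. Mo(CO)6 in wet MeCN then opens the ring to (Z)-3-amino-1-[3,5-bis(benzyloxy)-4-methoxyphenyl]-3-(2-hydroxy-3,4,5,6-tetramethoxyphenyl)prop-2-en-1-one F5. With the free phenol already in place, warm aqueous AcOH should suffice to exchange the amino group for oxygen and close the pyranone to flavone 19, from which step 12 follows.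

**Further compounds**

F1 | step 12 | rac-2-[3,5-bis(benzyloxy)-4-methoxyphenyl]-2,3-epoxy-5,6,7,8-tetramethoxy-2,3-dihydro-4H-chromen-4-one (cis-fused epoxide, racemic, one enantiomer drawn) | COc1c(OC)c(OC)c2C(=O)[C@H]3O[C@@]3(c3cc(OCc4ccccc4)c(OC)c(OCc4ccccc4)c3)Oc2c1OC
F2 | step 9 | 1,3-bis(benzyloxy)-2-methoxy-5-vinylbenzene | C=Cc1cc(OCc2ccccc2)c(OC)c(OCc2ccccc2)c1
F3 | step 9 | 5-[3,5-bis(benzyloxy)-4-methoxyphenyl]-3-[2-(methoxymethoxy)-3,4,5,6-tetramethoxyphenyl]-4,5-dihydroisoxazole (racemic) | COCOc1c(OC)c(OC)c(OC)c(OC)c1C1=NOC(c2cc(OCc3ccccc3)c(OC)c(OCc3ccccc3)c2)C1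
F4 | step 11 | 2-{5-[3,5-bis(benzyloxy)-4-methoxyphenyl]isoxazol-3-yl}-3,4,5,6-tetramethoxyphenol | COc1c(O)c(-c2cc(-c3cc(OCc4ccccc4)c(OC)c(OCc4ccccc4)c3)on2)c(OC)c(OC)c1OC
F5 | step 11 | (Z)-3-amino-1-[3,5-bis(benzyloxy)-4-methoxyphenyl]-3-(2-hydroxy-3,4,5,6-tetramethoxyphenyl)prop-2-en-1-one | COc1c(O)c(/C(N)=C/C(=O)c2cc(OCc3ccccc3)c(OC)c(OCc3ccccc3)c2)c(OC)c(OC)c1OC
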